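The oxolane core is read as a masked butenolide: C9 is the lactone carbonyl, C8 its α-carbon, C8' the β-carbon and C9' the acetal carbon of (5R)-5-menthyloxyfuran-2(5H)-one. One three-component operation adds the lithiated dithiane of O-benzylvanillin (ring B, C7') to C8' and traps the lactone enolate at C8 with TIPS-vanillin (ring C, C7), so the acetal centre dictates C8' and C8. Hydride reduction, desulfurisation and acid closure of the C7–O bond then give a differentiated oxolane core. The ring B phenol is freed and the erythro glycerol unit (ring A) is built by an auxiliary-controlled syn aldol with inversion at C7''. Final unmasking needs fluoride only.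

Key step: step 5

Remarks on the chemistry:
- Lignan locants are used: ring C with C7–C9 is the 2-aryl half of the oxolane, ring B with C7'–C9' the benzyl half, ring A with C7''–C9'' the glycerol unit.
- C7 forms in step 5 as a mixture of epimers, is written without a descriptor in 12–14 and is fixed in step 8.
- Ring B is carried as its benzyl ether and ring C as its TIPS ether. Hydrogenolysis is then needed only once, before the ring A carbinol exists, and the last step is a buffered fluoride treatment.
- Assumption: O-benzylvanillin, (R)-4-benzyloxazolidin-2-one and bromoacetyl bromide are taken as commercial.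

Step 1
Reactants: 1 furfural
Product: 2 5-hydroxyfuran-2(5H)-one (racemic)
Conditions: O2, hν, methylene blue (cat.), MeOH, rt
Reagents that add atoms: dioxygen, O=O
Why: Dye-sensitised photooxygenation, in which singlet oxygen adds across C2 and C5 of the furan in a [4+2] cycloaddition and methanolysis of the endoperoxide expels the formyl carbon, should give the hydroxybutenolide, whose racemic hemiacetal centre is resolved in step 2.

Step 2
Reactants: 2 5-hydroxyfuran-2(5H)-one; 3 (−)-menthol
Product: 4 (5R)-5-[(1R,2S,5R)-menthyloxy]furan-2(5H)-one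
Conditions: CSA (cat.), toluene, reflux, azeotropic removal of water; crystallise from petroleum ether; liquors re-equilibrated with CSA and recrystallised
Reagents that add atoms: none
Why: Acid-catalysed acetalisation of the hemiacetal gives both C5 epimers, and because they interconvert under acid while the (5R) epimer crystallises, a crystallisation-induced diastereomer transformation should funnel the material into the single (5R) acetal that later controls C8' and C8.

Step 3
Reactants: 5 O-benzylvanillin; 6 propane-1,3-dithiol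
Product: 7 2-(4-benzyloxy-3-methoxyphenyl)-1,3-dithiane
Conditions: BF3·OEt2 (cat.), CH2Cl2, 0 °C to rt
Reagents that add atoms: none
Why: Lewis-acid-catalysed dithioacetalisation of an aryl aldehyde, to which the benzyl ether is inert, installs the acyl-anion equivalent whose carbon becomes C7'.

Step 4
Reactants: 8 vanillin
Product: 9 3-methoxy-4-(triisopropylsilyloxy)benzaldehyde
Conditions: TIPSCl, imidazole, DMF, rt
Reagents that add atoms: triisopropylsilyl chloride, CC(C)[Si](Cl)(C(C)C)C(C)C
Why: Silylation of a phenol gives a hindered aryl TIPS ether that should survive organolithium, hydride, Ni2B and mild acid and falls only to fluoride at the end.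

Step 5
Reactants: 7 2-(4-benzyloxy-3-methoxyphenyl)-1,3-dithiane; 4 (5R)-5-menthyloxyfuran-2(5H)-one; 9 3-methoxy-4-(triisopropylsilyloxy)benzaldehyde
Product: 12 (3S,4R,5R)-4-[2-(4-benzyloxy-3-methoxyphenyl)-1,3-dithian-2-yl]-3-[hydroxy(3-methoxy-4-triisopropylsilyloxyphenyl)methyl]-5-[(1R,2S,5R)-menthyloxy]oxolan-2-one as a mixture of C7 epimers, via lithiated dithiane 10 (not isolated), via lithium lactone enolate 11 (not isolated)
Conditions: n-BuLi, THF, −78 °C; then 4, −78 °C; then 9, −78 °C; AcOH quench at −78 °C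
Reagents that add atoms: none
Why: n-BuLi removes the C2 proton of 7 and the soft, sulfur-stabilised benzylic anion 10 adds in Michael fashion to the β-carbon of 4 (C7'–C8' bond), after which the lithium lactone enolate 11 attacks aldehyde 9 in an aldol addition (C8–C7 bond). The closest known reaction type is the tandem conjugate addition–enolate trapping of lithiated 2-aryl-1,3-dithianes on γ-alkoxybutenolides, an established entry to lignan skeletons. No ring is closed. C8' is controlled by the (5R) acetal centre, whose menthyloxy group blocks one face so that 10 enters anti to it, and C8 is controlled by the new bulky dithianyl group at C8', the aldehyde approaching anti to it, which gives the 3,4-trans-4,5-trans lactone; C7 forms as an epimer mixture that step 8 erases. The step needs 1,4- over 1,2-addition, which the soft hindered anion and the unhindered β-carbon secure, and interception of the enolate before proton transfer or retro-aldol, which low temperature and a cold acidic quench secure.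

Step 6
Reactants: 12 tandem adduct
Product: 13 (2R,3R)-2-[2-(4-benzyloxy-3-methoxyphenyl)-1,3-dithian-2-yl]-3-[hydroxy(3-methoxy-4-triisopropylsilyloxyphenyl)methyl]butane-1,4-diol (C7 epimers)
Conditions: LiAlH4, THF, 0 °C; aqueous NaOH work-up
Reagents that add atoms: none
Why: Hydride reduction of the lactone gives the C9 carbinol and unmasks the acetal carbon as an aldehyde by loss of menthoxide from the ring-opened hemiacetal, which is reduced in turn to the C9' carbinol, while dithiane, benzyl ether and aryl silyl ether are inert at 0 °C and no stereocentre is touched.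

Step 7
Reactants: 13 dithiane triol
Product: 14 (2R,3R)-2-(4-benzyloxy-3-methoxybenzyl)-3-[hydroxy(3-methoxy-4-triisopropylsilyloxyphenyl)methyl]butane-1,4-diol (C7 epimers)
Conditions: NiCl2·6H2O, NaBH4, MeOH–THF, 0 °C
Reagents that add atoms: none
Why: Reductive desulfurisation of the benzylic dithioacetal with Ni2B generated in the flask converts C7' into the methylene group under conditions that, unlike more active nickel catalysts, should spare the aryl benzyl ether, the silyl ether and the C7 carbinol.

Step 8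
Reactants: 14 triol
Product: 15 [(2S,3R,4R)-4-(4-benzyloxy-3-methoxybenzyl)-2-(3-methoxy-4-triisopropylsilyloxyphenyl)oxolan-3-yl]methanol
Conditions: CSA (cat.), CH2Cl2, 0 °C to rt
Reagents that add atoms: none
Why: In this acid-catalysed cyclodehydration either C7 epimer ionises to the same ring C benzylic cation, which the C9' hydroxyl captures in a 5-exo closure that places the aryl group trans to the C8 hydroxymethyl group (7S), the reversible ionisation funnelling any cis ether to the trans ring, while catalytic acid at low temperature should keep Friedel–Crafts attack by ring B from competing.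

Step 9
Reactants: 15 oxolane alcohol
Product: 16 C9 triisopropylsilyl ether of 15
Conditions: TIPSCl, imidazole, DMAP (cat.), DMF, rt
Reagents that add atoms: triisopropylsilyl chloride, CC(C)[Si](Cl)(C(C)C)C(C)C
Why: Silylation of the only free hydroxyl protects C9–OH against the boron triflate and Mitsunobu steps with a group that leaves in the final fluoride treatment.

Step 10
Reactants: 16 bis-TIPS benzyl ether
Product: 17 ring B phenol (16 without the benzyl group)
Conditions: H2 (1 atm), Pd/C, EtOAc, rt
Reagents that add atoms: none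
Why: Hydrogenolysis of the aryl benzyl ether over Pd/C in a neutral solvent should free the ring B phenol faster than it touches the benzylic C7–O ring bond, and silyl ethers are inert to it.

Step 11
Reactants: 18 (R)-4-benzyloxazolidin-2-one; 19 bromoacetyl bromide
Product: 21 (R)-4-benzyl-3-(bromoacetyl)oxazolidin-2-one, via N-lithio oxazolidinone 20 (not isolated)
Conditions: n-BuLi, THF, −78 °C; then 19, −78 °C
Reagents that add atoms: none
Why: N-Acylation of the lithiated oxazolidinone by the acyl bromide, which is far more electrophilic than the alkyl bromide at −78 °C, gives the chiral bromoacetyl imide without touching its stereocentre.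

Step 12
Reactants: 17 ring B phenol; 21 (R)-4-benzyl-3-(bromoacetyl)oxazolidin-2-one
Product: 22 aryloxyacetyl imide (ring B oxygen of 17 bearing CH2C(=O)N of the auxiliary)
Conditions: K2CO3, acetone, rt
Reagents that add atoms: none
Why: In this Williamson etherification the ring B phenoxide displaces the bromide activated by the adjacent imide carbonyl, a fast SN2 reaction that carbonate in acetone allows without cleaving the imide or the silyl ethers.

Step 13
Reactants: 22 aryloxyacetyl imide; 9 3-methoxy-4-(triisopropylsilyloxy)benzaldehyde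
Product: 24 syn aldol adduct (R)-4-benzyl-3-[(2R,3S)-2-aryloxy-3-hydroxy-3-(3-methoxy-4-triisopropylsilyloxyphenyl)propanoyl]oxazolidin-2-one, via dibutylboron Z-enolate 23 (not isolated)
Conditions: Bu2BOTf, i-Pr2NEt, CH2Cl2, −78 to 0 °C; then 9, −78 to 0 °C; pH 7 buffer, MeOH, H2O2, 0 °C
Reagents that add atoms: none
Why: In this auxiliary-controlled boron aldol (Evans syn aldol) soft enolisation gives the Z-enolate 23, which reacts through a chair Zimmerman–Traxler transition state on the face remote from the benzyl group of the (R)-auxiliary, setting C8'' in its final sense and C7'' syn to it (threo), the epimer that step 14 inverts.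

Step 14
Reactants: 24 syn aldol adduct
Product: 25 (2R,3R)-3-(4-nitrobenzoyloxy) imide (anti, erythro)
Conditions: 4-nitrobenzoic acid, PPh3, DIAD, THF, 0 °C to rt
Reagents that add atoms: 4-nitrobenzoic acid, OC(=O)c1ccc(cc1)[N+](=O)[O-]
Why: In this Mitsunobu esterification the benzylic C7'' hydroxyl is activated as its oxyphosphonium salt and displaced by 4-nitrobenzoate in an SN2 reaction with inversion, which turns the threo adduct into the erythro series, the acidic nucleophile and low temperature disfavouring elimination and ionisation.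

Step 15
Reactants: 25 nitrobenzoate imide
Product: 26 (7''R,8''S)-erythro diol (tris-TIPS ether of the target)
Conditions: LiBH4, THF–MeOH, 0 °C to rt
Reagents that add atoms: none
Why: LiBH4 reduces the N-acyl oxazolidinone to the C9'' primary alcohol and cleaves the activated aryl ester reductively to free the C7'' alcohol, a hydride reduction that touches neither stereocentre nor the silyl ethers.

Step 16
Reactants: 26 tris-TIPS erythro diol
Product: 27 target CNP0158473.3
Conditions: Bu4NF, AcOH, THF, 0 °C to rt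
Reagents that add atoms: none
Why: Fluoride cleaves the three TIPS ethers while the AcOH buffer keeps the liberated phenols protonated, so that no quinone methide can form at C7 or C7'' and no benzylic C–O bond is exposed to acid or hydrogen.

Compound list
1 | furfural (furan-2-carbaldehyde) | O=Cc1ccco1 | starting material
2 | 5-hydroxyfuran-2(5H)-one (racemic) | OC1OC(=O)C=C1 | intermediate
3 | (−)-menthol, (1R,2S,5R)-2-isopropyl-5-methylcyclohexan-1-ol | C[C@@H]1CC[C@H]([C@@H](C1)O)C(C)C | starting material
4 | (5R)-5-[(1R,2S,5R)-menthyloxy]furan-2(5H)-one | C[C@@H]1CC[C@H]([C@@H](C1)O[C@H]2C=CC(=O)O2)C(C)C | intermediate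
5 | O-benzylvanillin (4-benzyloxy-3-methoxybenzaldehyde) | COc1cc(C=O)ccc1OCc1ccccc1 | starting material
6 | propane-1,3-dithiol | SCCCS | starting material
7 | 2-(4-benzyloxy-3-methoxyphenyl)-1,3-dithiane | COc1cc(C2SCCCS2)ccc1OCc1ccccc1 | intermediate
8 | vanillin | COc1cc(C=O)ccc1O | starting material
9 | 3-methoxy-4-(triisopropylsilyloxy)benzaldehyde | COc1cc(C=O)ccc1O[Si](C(C)C)(C(C)C)C(C)C | intermediate
10 | 2-lithio-2-(4-benzyloxy-3-methoxyphenyl)-1,3-dithiane (not isolated) | COc1cc(C2([Li])SCCCS2)ccc1OCc1ccccc1 | intermediate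
11 | lithium enolate of (4R,5R)-4-[2-(4-benzyloxy-3-methoxyphenyl)-1,3-dithian-2-yl]-5-menthyloxyoxolan-2-one (not isolated) | COc1cc(C2(SCCCS2)[C@H]3[C@H](O[C@@H]4C[C@H](C)CC[C@H]4C(C)C)OC(O[Li])=C3)ccc1OCc1ccccc1 | intermediate
12 | tandem adduct, (3S,4R,5R)-4-[2-(4-benzyloxy-3-methoxyphenyl)-1,3-dithian-2-yl]-3-[hydroxy(3-methoxy-4-triisopropylsilyloxyphenyl)methyl]-5-[(1R,2S,5R)-menthyloxy]oxolan-2-one, C7 epimers | COc1cc(C2(SCCCS2)[C@H]3[C@H](O[C@@H]4C[C@H](C)CC[C@H]4C(C)C)OC(=O)[C@@H]3C(O)c5ccc(O[Si](C(C)C)(C(C)C)C(C)C)c(OC)c5)ccc1OCc6ccccc6 | intermediate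
13 | dithiane triol, (2R,3R)-2-[2-(4-benzyloxy-3-methoxyphenyl)-1,3-dithian-2-yl]-3-[hydroxy(3-methoxy-4-triisopropylsilyloxyphenyl)methyl]butane-1,4-diol, C7 epimers | COc1cc(C2(SCCCS2)[C@@H](CO)[C@H](CO)C(O)c3ccc(O[Si](C(C)C)(C(C)C)C(C)C)c(OC)c3)ccc1OCc4ccccc4 | intermediate
14 | triol, (2R,3R)-2-(4-benzyloxy-3-methoxybenzyl)-3-[hydroxy(3-methoxy-4-triisopropylsilyloxyphenyl)methyl]butane-1,4-diol (4'-O-benzyl-4-O-TIPS-7-hydroxysecoisolariciresinol), C7 epimers | COc1cc(C[C@@H](CO)[C@H](CO)C(O)c2ccc(O[Si](C(C)C)(C(C)C)C(C)C)c(OC)c2)ccc1OCc3ccccc3 | intermediate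
15 | [(2S,3R,4R)-4-(4-benzyloxy-3-methoxybenzyl)-2-(3-methoxy-4-triisopropylsilyloxyphenyl)oxolan-3-yl]methanol (7,8-trans, 8,8'-cis) | COc1cc(C[C@H]2CO[C@H](c3ccc(O[Si](C(C)C)(C(C)C)C(C)C)c(OC)c3)[C@H]2CO)ccc1OCc4ccccc4 | intermediate
16 | 4'-O-benzyl-4,9-bis-O-TIPS oxolane core | COc1cc(C[C@H]2CO[C@H](c3ccc(O[Si](C(C)C)(C(C)C)C(C)C)c(OC)c3)[C@H]2CO[Si](C(C)C)(C(C)C)C(C)C)ccc1OCc4ccccc4 | intermediate
17 | 4,9-bis-O-TIPS oxolane core (ring B phenol free) | COc1cc(C[C@H]2CO[C@H](c3ccc(O[Si](C(C)C)(C(C)C)C(C)C)c(OC)c3)[C@H]2CO[Si](C(C)C)(C(C)C)C(C)C)ccc1O | intermediate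
18 | (R)-4-benzyloxazolidin-2-one | O=C1N[C@H](Cc2ccccc2)CO1 | starting material
19 | bromoacetyl bromide | BrCC(Br)=O | starting material
20 | N-lithio-(R)-4-benzyloxazolidin-2-one (not isolated) | [Li]N1[C@H](Cc2ccccc2)COC1=O | intermediate
21 | (R)-4-benzyl-3-(bromoacetyl)oxazolidin-2-one | BrCC(=O)N1[C@H](Cc2ccccc2)COC1=O | intermediate
22 | (R)-4-benzyl-3-(aryloxyacetyl)oxazolidin-2-one, aryloxy = ring B oxygen of 17 | COc1cc(C[C@H]2CO[C@H](c3ccc(O[Si](C(C)C)(C(C)C)C(C)C)c(OC)c3)[C@H]2CO[Si](C(C)C)(C(C)C)C(C)C)ccc1OCC(=O)N4[C@H](Cc5ccccc5)COC4=O | intermediate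
23 | dibutylboron Z-enolate of 22 (not isolated) | COc1cc(C[C@H]2CO[C@H](c3ccc(O[Si](C(C)C)(C(C)C)C(C)C)c(OC)c3)[C@H]2CO[Si](C(C)C)(C(C)C)C(C)C)ccc1O/C=C(\OB(CCCC)CCCC)N4[C@H](Cc5ccccc5)COC4=O | intermediate
24 | syn aldol adduct, (R)-4-benzyl-3-[(2R,3S)-2-aryloxy-3-hydroxy-3-(3-methoxy-4-triisopropylsilyloxyphenyl)propanoyl]oxazolidin-2-one (threo; 7''S,8''S after reduction) | COc1cc([C@H](O)[C@H](C(=O)N2[C@H](Cc3ccccc3)COC2=O)Oc4ccc(C[C@H]5CO[C@H](c6ccc(O[Si](C(C)C)(C(C)C)C(C)C)c(OC)c6)[C@H]5CO[Si](C(C)C)(C(C)C)C(C)C)cc4OC)ccc1O[Si](C(C)C)(C(C)C)C(C)C | intermediate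
25 | (2R,3R)-3-(4-nitrobenzoyloxy) imide (erythro, C7'' inverted) | COc1cc([C@@H](OC(=O)c7ccc(cc7)[N+](=O)[O-])[C@H](C(=O)N2[C@H](Cc3ccccc3)COC2=O)Oc4ccc(C[C@H]5CO[C@H](c6ccc(O[Si](C(C)C)(C(C)C)C(C)C)c(OC)c6)[C@H]5CO[Si](C(C)C)(C(C)C)C(C)C)cc4OC)ccc1O[Si](C(C)C)(C(C)C)C(C)C | intermediate
26 | (7''R,8''S)-erythro diol, 4,9,4''-tris-O-TIPS ether of the target | COc1cc([C@@H](O)[C@H](CO)Oc4ccc(C[C@H]5CO[C@H](c6ccc(O[Si](C(C)C)(C(C)C)C(C)C)c(OC)c6)[C@H]5CO[Si](C(C)C)(C(C)C)C(C)C)cc4OC)ccc1O[Si](C(C)C)(C(C)C)C(C)C | intermediate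
27 | CNP0158473.3 | COc1cc([C@@H](O)[C@H](CO)Oc2ccc(C[C@H]3CO[C@H](c4ccc(O)c(OC)c4)[C@H]3CO)cc2OC)ccc1O | target

Total step count: 16.
Longest linear sequence: 13 steps (steps 1, 2, 5–10 and 12–16).

Steps most likely to fail

Step 5. The enolate may be intercepted incompletely by the electron-rich aldehyde: proton transfer or retro-aldol on the way to work-up would leave material at the mono-adduct stage. The fallback separates the two bond formations. It sets out from 7 and 4: 10 is added to 4 as before, but the enolate is protonated cold with AcOH and the lactone (4R,5R)-4-[2-(4-benzyloxy-3-methoxyphenyl)-1,3-dithian-2-yl]-5-menthyloxyoxolan-2-one F1 is isolated and purified. F1 is then re-enolised with LiN(i-Pr)2 in THF at −78 °C to 11, free of any residual dithiane anion, and 9 is added in a separate directed aldol addition. The route is rejoined at 12.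

Step 8. The ring C benzylic cation may be captured by ring B in a Friedel–Crafts closure to an aryltetralin, or the 7,8-trans selectivity may be incomplete. The fallback closes the ring through a quinone methide and sets out from 14. Bu4NF/AcOH removes the ring C silyl group to give the 4-hydroxybenzylic triol 4'-O-benzyl-7-hydroxysecoisolariciresinol F2. With pyridinium p-toluenesulfonate in wet THF the free phenol should expel the C7 hydroxyl as a p-quinone methide, to which the C9' hydroxyl adds reversibly, giving the trans ether F3 at much lower acidity. Excess TIPSCl with imidazole then silylates the phenol and the C9 hydroxyl together, and the route is rejoined at 16.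

Step 14. Elimination across C7''–C8'' of the β-hydroxy imide, or partial ionisation at the benzylic centre with loss of stereochemical fidelity, may compete with the SN2 displacement. The fallback moves the inversion to a non-enolisable substrate and sets out from 24. LiBH4 first removes the auxiliary to give the threo (7''S,8''S) diol F4. TBSCl with imidazole silylates the primary C9'' hydroxyl to give the mono-TBS ether F5. Mitsunobu reaction with 4-nitrobenzoic acid then gives the inverted (7''R,8''S) 4-nitrobenzoate F6. LiBH4 cleaves the ester to the erythro alcohol F7, and Bu4NF/AcOH removes the TBS and the three TIPS groups. The route is rejoined at the target 27.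

Further compounds
F1 | step 5 | (4R,5R)-4-[2-(4-benzyloxy-3-methoxyphenyl)-1,3-dithian-2-yl]-5-[(1R,2S,5R)-menthyloxy]oxolan-2-one | COc1cc(C2(SCCCS2)[C@H]3[C@H](O[C@@H]4C[C@H](C)CC[C@H]4C(C)C)OC(=O)C3)ccc1OCc5ccccc5
F2 | step 8 | 4'-O-benzyl-7-hydroxysecoisolariciresinol (8R,8'R; C7 epimers; ring C phenol free) | COc1cc(C[C@@H](CO)[C@H](CO)C(O)c2ccc(O)c(OC)c2)ccc1OCc3ccccc3
F3 | step 8 | 4'-O-benzyl oxolane core (7S,8R,8'R) | COc1cc(C[C@H]2CO[C@H](c3ccc(O)c(OC)c3)[C@H]2CO)ccc1OCc4ccccc4
F4 | step 14 | (7''S,8''S)-threo diol, 4,9,4''-tris-O-TIPS | COc1cc([C@H](O)[C@H](CO)Oc2ccc(C[C@H]3CO[C@H](c4ccc(O[Si](C(C)C)(C(C)C)C(C)C)c(OC)c4)[C@H]3CO[Si](C(C)C)(C(C)C)C(C)C)cc2OC)ccc1O[Si](C(C)C)(C(C)C)C(C)C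
F5 | step 14 | 9''-O-TBS ether of the threo diol | COc1cc([C@H](O)[C@H](CO[Si](C)(C)C(C)(C)C)Oc2ccc(C[C@H]3CO[C@H](c4ccc(O[Si](C(C)C)(C(C)C)C(C)C)c(OC)c4)[C@H]3CO[Si](C(C)C)(C(C)C)C(C)C)cc2OC)ccc1O[Si](C(C)C)(C(C)C)C(C)C
F6 | step 14 | (7''R,8''S)-7''-O-(4-nitrobenzoyl) 9''-O-TBS ether | COc1cc([C@@H](OC(=O)c5ccc(cc5)[N+](=O)[O-])[C@H](CO[Si](C)(C)C(C)(C)C)Oc2ccc(C[C@H]3CO[C@H](c4ccc(O[Si](C(C)C)(C(C)C)C(C)C)c(OC)c4)[C@H]3CO[Si](C(C)C)(C(C)C)C(C)C)cc2OC)ccc1O[Si](C(C)C)(C(C)C)C(C)C
F7 | step 14 | (7''R,8''S)-erythro alcohol, 9''-O-TBS, 4,9,4''-tris-O-TIPS | COc1cc([C@@H](O)[C@H](CO[Si](C)(C)C(C)(C)C)Oc2ccc(C[C@H]3CO[C@H](c4ccc(O[Si](C(C)C)(C(C)C)C(C)C)c(OC)c4)[C@H]3CO[Si](C(C)C)(C(C)C)C(C)C)cc2OC)ccc1O[Si](C(C)C)(C(C)C)C(C)C
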